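The route rests on cutting the C3–C4 bond (CH2–C=O) of the 2,2-dimethylchroman-4-one ring (ring C, fused to the hexasubstituted ring B). The key step exploits the fact that C4 is an aryl ketone beside a methylene (C3) held by the quaternary, oxygen-bearing C2. A ring-B aryl aldehyde and an ArO–CMe2–CH=N2 arm, generated in the flask from a non-enolisable dialdehyde via its mono-tosylhydrazone, should close ring C by diazo addition, 1,2-hydride shift and loss of N2, giving the ketone directly. The chromanone, built from coenzyme Q0, is joined to a fluoro-formyl benzoate (ring A) by SNAr; lactonisation and double O-demethylation finish the depsidone.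

Key step: step 5

Remark: the target has no stereocentre. Chroman numbering (O1, C2, C3, C4, C4a, C5–C8, C8a) is used for rings B and C; ring A is the formyl-bearing benzoate ring.

Step 1
Reactants: 1 coenzyme Q0 (2,3-dimethoxy-5-methyl-1,4-benzoquinone)
Product: 2 ubiquinol-0 (2,3-dimethoxy-5-methylbenzene-1,4-diol)
Conditions: Na2S2O4, H2O/EtOAc, rt, Ar
Reagents that add atoms: none
Why: Dithionite reduction of a quinone to its hydroquinone should be fast and clean and only adds two hydrogens.

Step 2
Reactants: 2 ubiquinol-0
Product: 3 hydroquinone aldehyde (2,5-dihydroxy-3,4-dimethoxy-6-methylbenzaldehyde)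
Conditions: MgCl2, Et3N, (CH2O)n, MeCN, reflux, Ar; aq. HCl
Reagents that add atoms: paraformaldehyde (as formaldehyde) C=O
Why: Magnesium-phenoxide-directed ortho-formylation (Casnati–Skattebøl reaction) should place the formyl group at the only free ring position, ortho to one hydroxyl, with a second formaldehyde acting as hydride acceptor.

Step 3
Reactants: 3 hydroquinone aldehyde
Product: 4 MOM ether (2-hydroxy-3,4-dimethoxy-5-(methoxymethoxy)-6-methylbenzaldehyde)
Conditions: MOMCl (1.05 equiv), iPr2NEt, CH2Cl2, 0 °C
Reagents that add atoms: chloromethyl methyl ether COCCl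
Why: Selective O-alkylation (MOM acetal formation) should occur at the 5-hydroxyl because the 2-hydroxyl is deactivated by its hydrogen bond to the formyl group.

Step 4
Reactants: 4 MOM ether; 5 α-bromoisobutyraldehyde (2-bromo-2-methylpropanal)
Product: 6 dialdehyde (3,4-dimethoxy-5-(methoxymethoxy)-6-methyl-2-[(2-methyl-1-oxopropan-2-yl)oxy]benzaldehyde)
Conditions: Cs2CO3, DMF, rt to 50 °C
Reagents that add atoms: none
Why: Williamson-type O-alkylation of the phenoxide at the carbonyl-activated tertiary bromide should install the O–CMe2–CHO arm, and neither aldehyde of the product can enolise under the base.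

Step 5
Reactants: 6 dialdehyde
Product: 9 chromanone (7,8-dimethoxy-6-(methoxymethoxy)-2,2,5-trimethylchroman-4-one), via mono-tosylhydrazone 7 (not isolated), via diazoalkane 8 (not isolated)
Conditions: TsNHNH2 (1.0 equiv), MeOH, 0 °C to rt; evaporate; then K2CO3, 1,4-dioxane, 110 °C
Reagents that add atoms: none
Why: Tosylhydrazide should condense only with the aliphatic, strongly electrophilic α-aryloxy aldehyde of 6, because the aryl aldehyde is flanked by two ortho substituents and deactivated by its ortho and para oxygen donors, and carbonate then effects Bamford–Stevens loss of sulfinate from 7 to the non-stabilised diazoalkane 8. The nucleophilic diazo carbon (future C3) adds to the neighbouring formyl carbon (future C4) in a 6-exo-trig closure of ring C, and the resulting alkoxide–diazonium betaine collapses by 1,2-hydride shift from C4 to C3 with loss of dinitrogen, which delivers the C4 ketone at the correct oxidation level. The closest known reaction type is the base-mediated reductive coupling of N-tosylhydrazones with aryl aldehydes to ketones (Büchner–Curtius–Schlotterbeck reaction of diazoalkanes), run here intramolecularly. No stereocentre remains in the product, since the two transient sp3 centres at C3 and C4 are levelled by the hydride shift. The step needs hydride shift to win over epoxide closure and aryl migration, and ring closure to outpace carbene formation; the six-membered tether, the Thorpe–Ingold effect of the gem-dimethyl group at C2 and a cation-bridged gauche alkoxide–diazonium arrangement that puts the C4–H bond antiperiplanar to the leaving dinitrogen should secure this.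

Step 6
Reactants: 9 chromanone
Product: 10 phenol (7-hydroxy-8-methoxy-6-(methoxymethoxy)-2,2,5-trimethylchroman-4-one)
Conditions: NaSEt, DMF, 100 °C; aq. HCl
Reagents that add atoms: none
Why: Nucleophilic (SN2) O-demethylation by thiolate should cleave the C7 methyl ether selectively because its phenoxide is para to the C4 ketone and doubly ortho-crowded, while the MOM acetal and the C8 methyl ether (meta to the ketone) resist thiolate.

Step 7
Reactants: 11 fluoroanisole (1-fluoro-3-methoxy-5-methylbenzene)
Product: 12 aryl bromide (2-bromo-1-fluoro-5-methoxy-3-methylbenzene)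
Conditions: NBS, MeCN, 0 °C to rt
Reagents that add atoms: N-bromosuccinimide O=C1CCC(=O)N1Br
Why: Electrophilic aromatic bromination with NBS in acetonitrile is para-selective for anisoles, so bromine should enter the position between fluorine and methyl.

Step 8
Reactants: 12 aryl bromide
Product: 13 bromo aldehyde (3-bromo-2-fluoro-6-methoxy-4-methylbenzaldehyde)
Conditions: LiN(iPr)2, THF, −78 °C; DMF; aq. HCl
Reagents that add atoms: N,N-dimethylformamide CN(C)C=O
Why: Directed ortho-metalation at the most acidic C–H, flanked by fluorine and methoxy, followed by formylation with DMF should give the aldehyde, since the amide base does not exchange bromine and the low temperature prevents loss of LiF to an aryne.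

Step 9
Reactants: 13 bromo aldehyde
Product: 14 PMB ester (4-methoxybenzyl 2-fluoro-3-formyl-4-methoxy-6-methylbenzoate)
Conditions: Pd(OAc)2 (cat.), Xantphos (cat.), CO (1 atm), 4-MeOC6H4CH2OH, Et3N, toluene, 90 °C
Reagents that add atoms: carbon monoxide [C-]#[O+]; 4-methoxybenzyl alcohol COc1ccc(CO)cc1
Why: Palladium-catalysed alkoxycarbonylation of the aryl bromide should install the acid-labile ester, and the weak amine base leaves the aldehyde and the C–F bond untouched.

Step 10
Reactants: 10 phenol; 14 PMB ester
Product: 15 diaryl ether (4-methoxybenzyl 3-formyl-4-methoxy-2-{[8-methoxy-6-(methoxymethoxy)-2,2,5-trimethyl-4-oxochroman-7-yl]oxy}-6-methylbenzoate)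
Conditions: Cs2CO3, DMF, 60 °C
Reagents that add atoms: none
Why: Nucleophilic aromatic substitution (SNAr) by the C7 phenoxide, the only free hydroxyl of 10, at the fluoride activated by an ortho formyl and an ortho ester group should fix the diaryl ether regiochemistry.

Step 11
Reactants: 15 diaryl ether
Product: 17 depsidone dimethyl ether (the target carrying OMe in place of both OH groups), via hydroxy acid 16 (not isolated)
Conditions: TFA/CH2Cl2 (1:1), anisole, H2O (5 equiv), rt; concentrate; then (CF3CO)2O, toluene, 0 °C to rt
Reagents that add atoms: none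
Why: Acidolysis should remove the PMB ester and the MOM ether together, and mixed-anhydride lactonisation of the hindered acid onto the only free phenol (C6–OH) then closes the seven-membered depsidone ring without ambiguity because the C8 oxygen is still methylated.

Step 12
Reactants: 17 depsidone dimethyl ether
Product: 18 target depsidone CNP0271978.0
Conditions: BBr3, CH2Cl2, −78 to 0 °C; H2O
Reagents that add atoms: none
Why: Lewis-acid ether cleavage by BBr3 should remove both aryl methyl ethers (the chelated one ortho to the ring-A aldehyde and the twisted C8 one), while the aryl lactone, both carbonyl groups and the vinylogous-ester-type O1 of ring C are expected to survive at low temperature.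

Compound list
1 | coenzyme Q0 (2,3-dimethoxy-5-methyl-1,4-benzoquinone) | COC1=C(OC)C(=O)C(C)=CC1=O | starting material
2 | ubiquinol-0 (2,3-dimethoxy-5-methylbenzene-1,4-diol) | COc1c(OC)c(O)c(C)cc1O | intermediate
3 | hydroquinone aldehyde (2,5-dihydroxy-3,4-dimethoxy-6-methylbenzaldehyde) | COc1c(OC)c(O)c(C)c(C=O)c1O | intermediate
4 | MOM ether (2-hydroxy-3,4-dimethoxy-5-(methoxymethoxy)-6-methylbenzaldehyde) | COCOc1c(C)c(C=O)c(O)c(OC)c1OC | intermediate
5 | α-bromoisobutyraldehyde (2-bromo-2-methylpropanal) | CC(C)(Br)C=O | starting material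
6 | dialdehyde (3,4-dimethoxy-5-(methoxymethoxy)-6-methyl-2-[(2-methyl-1-oxopropan-2-yl)oxy]benzaldehyde) | COCOc1c(C)c(C=O)c(OC(C)(C)C=O)c(OC)c1OC | intermediate
7 | mono-tosylhydrazone (E) of 6 at the aliphatic aldehyde (N'-{2-[2-formyl-5,6-dimethoxy-4-(methoxymethoxy)-3-methylphenoxy]-2-methylpropylidene}-4-methylbenzenesulfonohydrazide) | COCOc1c(C)c(C=O)c(OC(C)(C)/C=N/NS(=O)(=O)c2ccc(C)cc2)c(OC)c1OC | intermediate
8 | diazoalkane (2-[(1-diazo-2-methylpropan-2-yl)oxy]-3,4-dimethoxy-5-(methoxymethoxy)-6-methylbenzaldehyde) | COCOc1c(C)c(C=O)c(OC(C)(C)C=[N+]=[N-])c(OC)c1OC | intermediate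
9 | chromanone (7,8-dimethoxy-6-(methoxymethoxy)-2,2,5-trimethylchroman-4-one) | COCOc1c(C)c2C(=O)CC(C)(C)Oc2c(OC)c1OC | intermediate
10 | phenol (7-hydroxy-8-methoxy-6-(methoxymethoxy)-2,2,5-trimethylchroman-4-one) | COCOc1c(C)c2C(=O)CC(C)(C)Oc2c(OC)c1O | intermediate
11 | fluoroanisole (1-fluoro-3-methoxy-5-methylbenzene) | COc1cc(C)cc(F)c1 | starting material
12 | aryl bromide (2-bromo-1-fluoro-5-methoxy-3-methylbenzene) | COc1cc(C)c(Br)c(F)c1 | intermediate
13 | bromo aldehyde (3-bromo-2-fluoro-6-methoxy-4-methylbenzaldehyde) | COc1cc(C)c(Br)c(F)c1C=O | intermediate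
14 | PMB ester (4-methoxybenzyl 2-fluoro-3-formyl-4-methoxy-6-methylbenzoate) | COc1ccc(COC(=O)c2c(C)cc(OC)c(C=O)c2F)cc1 | intermediate
15 | diaryl ether (4-methoxybenzyl 3-formyl-4-methoxy-2-{[8-methoxy-6-(methoxymethoxy)-2,2,5-trimethyl-4-oxochroman-7-yl]oxy}-6-methylbenzoate) | COCOc1c(C)c2C(=O)CC(C)(C)Oc2c(OC)c1Oc1c(C=O)c(OC)cc(C)c1C(=O)OCc1ccc(OC)cc1 | intermediate
16 | hydroxy acid (3-formyl-2-[(6-hydroxy-8-methoxy-2,2,5-trimethyl-4-oxochroman-7-yl)oxy]-4-methoxy-6-methylbenzoic acid) | COc1c(Oc2c(C=O)c(OC)cc(C)c2C(=O)O)c(O)c(C)c2C(=O)CC(C)(C)Oc12 | intermediate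
17 | depsidone dimethyl ether (target with OMe at the ring-A hydroxyl and at C8) | Cc1cc(OC)c(C=O)c2c1C(=O)Oc1c(C)c3c(c(OC)c1O2)OC(C)(C)CC3=O | intermediate
18 | target depsidone CNP0271978.0 | Cc1cc(O)c(C=O)c2c1C(=O)Oc1c(C)c3c(c(O)c1O2)OC(C)(C)CC3=O | target

Total step count: 12. Longest linear sequence: 9 steps (steps 1–6 and 10–12); ring A is made in 3 steps (steps 7–9).

Steps most likely to fail

Step 5 (key step). Tosylhydrazide may condense unselectively with the aryl aldehyde. The diazoalkane may also lose nitrogen thermally (carbene 1,2-shift) before it closes the ring, or the betaine may collapse by epoxide closure or aryl migration instead of hydride shift. The fallback sets out from dialdehyde 6. An intramolecular crossed benzoin reaction under N-heterocyclic carbene catalysis (3-benzyl-5-(2-hydroxyethyl)-4-methylthiazolium chloride, Et3N, EtOH, 70 °C) should form the same C3–C4 bond and give racemic 3-hydroxy-7,8-dimethoxy-6-(methoxymethoxy)-2,2,5-trimethylchroman-4-one F1. The aryl-conjugated ketone is the expected thermodynamic acyloin under the basic, enediol-equilibrating conditions. Reductive removal of the α-hydroxyl with SmI2 (THF/MeOH, −78 °C) would come back to the route at chromanone 9.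

Step 10. The substitution may stall because both the phenoxide oxygen and the fluorine-bearing carbon are flanked on both sides, so that ester cleavage or condensation at the aldehyde takes over. The fallback sets out from phenol 10 and the smaller bromo aldehyde 13 (Cs2CO3, DMSO, 80 °C), which should give the diaryl ether 3-bromo-6-methoxy-2-{[8-methoxy-6-(methoxymethoxy)-2,2,5-trimethyl-4-oxochroman-7-yl]oxy}-4-methylbenzaldehyde F2. Removal of the MOM group (TFA/CH2Cl2/H2O, rt) gives 3-bromo-2-[(6-hydroxy-8-methoxy-2,2,5-trimethyl-4-oxochroman-7-yl)oxy]-6-methoxy-4-methylbenzaldehyde F3. A palladium-catalysed carbonylative lactonisation of the aryl bromide onto the C6 phenol (Pd(OAc)2, Xantphos, CO, Et3N, toluene, 100 °C) would then close the seven-membered lactone and come back to the route at depsidone dimethyl ether 17.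

Step 4. The hindered, hydrogen-bonded phenoxide may alkylate slowly, so that dehydrobromination of 5 to methacrolein followed by conjugate addition (wrong, primary ether) or decomposition of 5 competes. The fallback sets out from phenol 4. Palladium-catalysed O-(1,1-dimethylallyl)ation with tert-butyl 2-methylbut-3-en-2-yl carbonate (Pd(PPh3)4, THF, 0 °C) should give 3,4-dimethoxy-5-(methoxymethoxy)-6-methyl-2-[(2-methylbut-3-en-2-yl)oxy]benzaldehyde F4. Lemieux–Johnson cleavage of its vinyl group (OsO4 cat., NaIO4, 2,6-lutidine, dioxane/H2O) would come back to the route at dialdehyde 6.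

Further compounds
F1 | step 5 | racemic 3-hydroxy-7,8-dimethoxy-6-(methoxymethoxy)-2,2,5-trimethylchroman-4-one | COCOc1c(C)c2C(=O)C(O)C(C)(C)Oc2c(OC)c1OC
F2 | step 10 | 3-bromo-6-methoxy-2-{[8-methoxy-6-(methoxymethoxy)-2,2,5-trimethyl-4-oxochroman-7-yl]oxy}-4-methylbenzaldehyde | COCOc1c(C)c2C(=O)CC(C)(C)Oc2c(OC)c1Oc1c(C=O)c(OC)cc(C)c1Br
F3 | step 10 | 3-bromo-2-[(6-hydroxy-8-methoxy-2,2,5-trimethyl-4-oxochroman-7-yl)oxy]-6-methoxy-4-methylbenzaldehyde | COc1c(Oc2c(C=O)c(OC)cc(C)c2Br)c(O)c(C)c2C(=O)CC(C)(C)Oc12
F4 | step 4 | 3,4-dimethoxy-5-(methoxymethoxy)-6-methyl-2-[(2-methylbut-3-en-2-yl)oxy]benzaldehyde | COCOc1c(C)c(C=O)c(OC(C)(C)C=C)c(OC)c1OC
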